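The runs are calculated on assumed constants; scatter was added.

Read this flask by its leftover. Let L be the fraction of starting material still there. If the rate follows what is left, L = exp(−t/τ), so τ = −t/ln L; call it the leftover constant, a pseudo-first-order time constant averaged over the run.

| flask | starting material | second substrate | free enzyme | remark |
|---|---|---|---|---|
| larch | 0.012 M | 0.0216 M | 1.3 µM | run made earlier |
| birch | 0.027 M | 0.0216 M | 1.3 µM | run made earlier |
| maple | 0.018 M | 0.043 M | 1.3 µM | run made earlier |
| flask | 0.018 M | 0.0216 M | 1.3 µM |  |

- larch (time / h: target / %, starting material / %): 1.50: 11, 93; 3.00: 22, 78; 5.00: 35, 67; 6.00: 38, 61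
- birch (time / h: target / %, starting material / %): 0.500: 4, 98; 1.00: 4, 94; 2.50: 13, 89; 6.00: 25, 76
- maple (time / h: target / %, starting material / %): 0.833: 5, 96; 2.00: 12, 89; 4.00: 21, 77; 6.00: 35, 66

(readings scatter by 2 percentage points)

- no earlier run changes the charge of free enzyme; that part of a forecast is a guess

* apparent order in second substrate when 20% of the starting material are converted (percent change of the rate of making target for one percent more second substrate charged)
* apparent order in free enzyme when 20% of the starting material are converted (percent change of the rate of making target for one percent more free enzyme charged)

At 6.00 h, larch gives 12.1 h and birch 21.9 h. Both match this flask in second substrate, so assume a straight line in the charge of starting material, which gives this flask 16.0 h, its leftover constant. Expect this flask to reach 20% conversion at 3.58 h and to hold 68.8% at 6.00 h.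

Maple has the same starting material and twice the second substrate, and its constant, 14.4 h, is shorter than this flask's. So my order in second substrate is 0.152, a run average that I take as the order at 20% conversion, read from single readings with their scatter. Don't change the free enzyme charge: no earlier run did, so that order is a guess.

The forecast says 0.2 for second substrate, above mine, and 1 for free enzyme, since “A catalyst normally gives first order”.

This flask gives an order of 0.34 in second substrate and 1.0 in free enzyme.

second complex ⇌ free enzyme + target (K = 0.0180 M, k = 2680 h⁻¹); first complex ⇌ loaded enzyme + first product (K = 0.0160 M, k = 2910 h⁻¹); starting material + free enzyme ⇌ first complex (K = 110 L mol⁻¹, k = 5.32 × 10⁵ L mol⁻¹ h⁻¹); second substrate + loaded enzyme ⇌ second complex (K = 90.0 L mol⁻¹, k = 1.76 × 10⁶ L mol⁻¹ h⁻¹) At 6.00 h this flask held 70.6%, so its leftover constant is 17.3 h, longer than my 16.0 h. Part of this flask's order in second substrate comes from the backward run from second complex to second substrate and loaded enzyme: remove that run and the order falls from 0.34 to 0.045.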